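You charge substrate and capture agent into a closed, stirred flask. Substrate turns reversibly into intermediate A and, on a side path, into intermediate B. Intermediate A goes on to target, or meets capture agent and becomes trapped intermediate. Substrate also decomposes slowly.

    substrate ⇌ intermediate A (K1 = 1.2, k1 = 0.0025 s⁻¹)
    substrate ⇌ intermediate B (K2 = 0.45, k2 = 0.0057 s⁻¹)
    intermediate A → target (k3 = 0.0051 s⁻¹)
    capture agent + intermediate A → trapped intermediate (k4 = 0.053 L mol⁻¹ s⁻¹)
    substrate → decomposition product (k5 = 1.7 × 10⁻⁵ s⁻¹)

| flask | substrate | capture agent | time |
|---|---|---|---|
| violet | 0.20 M | 0.0100 M | 30 min |
| ochre | 0.20 M | 0.0200 M | 30 min |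
| grey | 0.20 M | 0.0400 M | 30 min |
| green | 0.20 M | 0.0800 M | 30 min |
| teal | 0.20 M | 0.150 M | 30 min |

- "hardly changes" means that all values lie within two and a half points (for a concentration: within two and a half percent of the largest)
- run time (violet): 30 min

* amount of target at the end, in percent of the substrate charged for violet, ochre, grey, green, teal, in this order
* how that number moves from the first to the last of them (hardly changes / falls, then rises / falls all the way / rises all the way / rises, then falls)

Keep a ledger of the substrate, starting with the two exits of intermediate A. Target grows as 0.0051 s⁻¹ times c(intermediate A), and trapped intermediate grows as 0.053 L mol⁻¹ s⁻¹ times c(capture agent) times c(intermediate A). c(intermediate A) cancels in the ratio, and what stays frozen is 0.0962 M, the even-split concentration, the c(capture agent) at which intermediate A leaves equally by both exits; it is a selectivity factor. Adding up the small steps, target made equals this concentration times ln(agent charged / agent left). Against the substrate charge, that multiplier is 48.1 %.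

Next entry: how much gets through intermediate A? Step 2 has a forward half-life of 2.0 min, shorter than the 30 min of the run, so I hold substrate and intermediate B in equilibrium. Intermediate A has a half-life of 2.3 min by step 3 alone, also shorter than the run, so I hold it steady. Leaving the agent aside, 71.0 % of what enters intermediate A goes forward. The pool therefore decays at 0.0734 min⁻¹, which leaves 11.0 % as substrate and intermediate B, with 2.65 % as intermediate A. Decomposition has a half-life of 11 h, far longer than the run, so I book nothing there. That leaves 86.3 % to divide between target and trapped intermediate, and I take this figure for each flask.

Now close the books. In violet the agent charge is 5.00 % of the substrate. If it were spent, target would be 81.3 %, but the rule then leaves 18.5 % of the agent, so trapped intermediate is 4.08 % and target 82.2 %. In teal I try two values. With 50.0 % of the agent left, target plus trapped comes to 70.8 %; with 33.3 % left, it comes to 103 %. Interpolating to the through-put gives target 42.8 % in teal, less than the 82.2 % of violet. At equal through-put, a larger charge books more to trapped intermediate, so I expect the row to fall all the way.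

The forecast gives 81 %, 77.5 %, 71 %, 60 % and 45 %, falls all the way, on the grounds that “the yield falls steadily with dose”.

The simulation gives 80.2 %, 76.8 %, 70.3 %, 59.0 % and 44.2 %: falls all the way.

In violet, half of the turnover of intermediate A into target was done by 10.1 min, target stood at 55.2 % after 15.0 min, and capture agent sank to 19 % of its charge at the end. In teal, 5.6 % of the substrate and 40 % of the agent still stood at the end, with target plus trapped intermediate at 89.3 % against 84.3 % in violet. The agent left in violet gives target 79.9 % by the even-split rule, and the agent left in teal gives 44.1 %.

The numbers of this flask are made up; the run is a simulation.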